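The numbers of this flask stand for no real mixture; the result is computed.

A leftover started my reckoning: how much substrate must this flask still hold once its catalyst has been trapped, and what does that loss do to the rate on the way?

substrate 10 mM; reagent 1.05 equiv; capture agent 10.0 mM; free catalyst 5 mol%

* apparent order in reagent when 20% of the substrate are converted (percent change of the rate of making target for one percent more reagent charged)
* apparent order in free catalyst when 20% of the substrate are converted (percent change of the rate of making target for one percent more free catalyst charged)

    substrate + catalyst intermediate A → catalyst intermediate B (k1 = 8.2 L mol⁻¹ min⁻¹)
    catalyst intermediate B → catalyst intermediate C (k2 = 0.026 min⁻¹)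
    reagent + free catalyst ⇌ catalyst intermediate A (K3 = 51 L mol⁻¹, k3 = 1.8 L mol⁻¹ min⁻¹)
    catalyst intermediate A + capture agent → trapped intermediate (k4 = 0.32 L mol⁻¹ min⁻¹)
    catalyst intermediate C ⇌ free catalyst + target (K5 = 0.0045 M, k5 = 0.012 min⁻¹)

Free catalyst takes up reagent to give catalyst intermediate A. That intermediate either meets substrate and goes on through intermediates B and C to target and free catalyst, or meets capture agent and becomes trapped intermediate.

In the first instants I counted turnovers at that fork. Substrate takes intermediate A at 118 d⁻¹ and capture agent takes it at 4.6 d⁻¹, so going on is faster by 25.6 to one, whatever the amount of A, which cancels from the ratio.

Through the middle of the run those odds shrink with the substrate, while I held the capture agent near its charge, the catalyst charge of 0.500 mM being far less than it, at 5.00% of it. Dividing the two rates and integrating, the logarithm of substrate charged over substrate left grows in proportion to the catalyst trapped.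

With the whole charge trapped, that logarithm is the rate constant of the substrate step times the catalyst charge, over the rate constant of capture times the capture agent: 1.28. I call this the turnover budget, the logarithmic fall in substrate that the catalyst charge can pay for. With the catalyst gone, then, I expected about 27.8% of the substrate to remain.

At the moment asked about, the conversion had cost 0.223 of that budget, so 17.4% of the catalyst was trapped, or 0.0871 mM. The catalyst charge cancels from that amount, so a larger charge loses the same quantity. If the rate follows surviving catalyst, the order in free catalyst is 1.21. For reagent I went only as far as a bound: one percent more charged is a larger share of what remains, and an order of one in remaining reagent gives 1.24.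

The forecast gave 0.65 for reagent, within 0.55 to 0.75, and 1.22 for free catalyst, within 1.1 to 1.32, holding the trapped amount “almost independent of reagent or catalyst charge”.

The simulation gave 0.66 for reagent and 1.2 for free catalyst, both inside those ranges.

After 150 d this flask held 26.9% of its substrate, against my estimate of 27.8%. Taking away the capture step moved its order in free catalyst from 1.2 to 1.0. The flask with twice the free catalyst has a budget of 2.56 and pays the same 0.223, so surviving catalyst predicts a rate factor of 2.21, and that flask gave 2.25.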